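**Plan**

- Retrosynthetic cuts, in order: the C19 acetate and the C8, C15 and C19 oxygens (one hydride reduction of an 8α,17-epoxide, a C15 enoate and a C19 ester); C13=C14 (olefination of a methyl ketone); the C3 oxygen (deoxygenation); C4–C5 together with C9–C10 (oxidative radical bicyclisation); C1–C2 (acetoacetate dianion alkylation). This leads to geranylacetone, ethyl 2-methylacetoacetate and (−)-8-phenylmenthol.
- Enabling feature: C4 is quaternary, carries the oxidised carbon C19 and adjoins C3, so it can be the α-carbon of a 2-methyl-3-oxo ester. The methyl-bearing carbons C4, C10 and C8 stand 1,5 to one another across rings A and B, so both rings map onto an (E,E)-1,5-diene and each closure is 6-endo to a tertiary radical. The last radical (C8, next to C17) ends as the exocyclic alkene that later gives the tertiary alcohol.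
- Forward order: chain assembly; ring A (C4–C5) then ring B (C9–C10) in one flask; side-chain enoate; C3 deoxygenation; C8 epoxide; global reduction; acetate adjustment.
- Stereochemistry: C4, C5, C10 and C9 come from the cascade (both C4 epimers of the precursor converge, ester axial, chair–chair array, face chosen by the 8-phenylmenthyl ester). C8 comes from α-face epoxidation and hydride opening. C13=C14 comes from an E-selective olefination.

Key step: step 6

Assumption: the (1R,2S,5R)-8-phenylmenthyl ester is taken to shield the face of the planar C4 radical whose blocking gives the 4R, 19-ester-axial series drawn; if the sense proved opposite, the (1S,2R,5S) alcohol would be used in step 1 with no other change.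

**Route**

Step 1
Reactants: 1 (−)-8-phenylmenthol; 2 ethyl 2-methyl-3-oxobutanoate
Product: 3 (1R,2S,5R)-8-phenylmenthyl 2-methyl-3-oxobutanoate (C2 epimers)
Conditions: DMAP (0.3 equiv), toluene, reflux, 4 Å sieves (removal of EtOH)
Reagents that add atoms: none
Why: DMAP-promoted transesterification of a β-keto ester runs through the acylketene and therefore accepts the hindered secondary alcohol; the α-carbon stays an epimeric mixture, which does not matter.

Step 2
Reactants: 4 (5E)-geranylacetone
Product: 5 2-[(3E)-4,8-dimethylnona-3,7-dien-1-yl]-2-methyl-1,3-dioxolane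
Conditions: ethylene glycol, PPTS (cat.), benzene, reflux, Dean–Stark
Reagents that add atoms: ethylene glycol, OCCO
Why: acid-catalysed ketalisation masks the methyl ketone against the strongly basic dianion of step 5.

Step 3
Reactants: 5 2-[(3E)-4,8-dimethylnona-3,7-dien-1-yl]-2-methyl-1,3-dioxolane
Product: 6 (2E,6E)-2,6-dimethyl-9-(2-methyl-1,3-dioxolan-2-yl)nona-2,6-dien-1-ol
Conditions: SeO2 (0.3 equiv), t-BuOOH (2 equiv, in decane), CH2Cl2, 0 °C to rt, stopped at partial conversion, 5 recycled
Reagents that add atoms: selenium dioxide, O=[Se]=O (oxygen donor); tert-butyl hydroperoxide, CC(C)(C)OO (restores it)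
Why: catalytic SeO2 allylic oxidation (ene reaction then [2,3]-sigmatropic shift) selects the E-methyl of the terminal trisubstituted alkene and gives the E-allylic alcohol.

Step 4
Reactants: 6 (2E,6E)-2,6-dimethyl-9-(2-methyl-1,3-dioxolan-2-yl)nona-2,6-dien-1-ol
Product: 7 2-[(3E,7E)-9-bromo-4,8-dimethylnona-3,7-dien-1-yl]-2-methyl-1,3-dioxolane
Conditions: CBr4, PPh3, CH2Cl2, −20 to 0 °C, used at once
Reagents that add atoms: carbon tetrabromide, BrC(Br)(Br)Br
Why: Appel bromination is neutral, so the primary allylic alcohol is converted without allylic transposition and without loss of the ketal.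

Step 5
Reactants: 3 (1R,2S,5R)-8-phenylmenthyl 2-methyl-3-oxobutanoate; 7 2-[(3E,7E)-9-bromo-4,8-dimethylnona-3,7-dien-1-yl]-2-methyl-1,3-dioxolane
Product: 9 8-phenylmenthyl (6E,10E)-14,14-(ethylenedioxy)-2,6,10-trimethyl-3-oxopentadeca-6,10-dienoate (C2 epimers), via sodium lithium dianion 8 (not isolated)
Conditions: 3, NaH, THF, 0 °C; n-BuLi, 0 °C; then 7, 0 °C to rt; AcOH quench
Reagents that add atoms: none
Why: γ-alkylation of a β-keto ester dianion by a primary allylic bromide (SN2) forms C1–C2 and leaves both alkene geometries untouched.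

Step 6
Reactants: 9 8-phenylmenthyl (6E,10E)-14,14-(ethylenedioxy)-2,6,10-trimethyl-3-oxopentadeca-6,10-dienoate
Product: 11 8-phenylmenthyl 3,13-dioxo-14,15-dinorlabd-8(17)-en-19-oate, via ketal-protected bicycle 10 (not isolated)
Conditions: Mn(OAc)3·2H2O (2.2 equiv), Cu(OAc)2·H2O (1 equiv), degassed AcOH, 20 °C; then 1 M HCl, THF, 20 °C; minor diastereomers removed by chromatography
Reagents that add atoms: water, O (C13 carbonyl oxygen after ketal hydrolysis)
Why: Mn(OAc)3 oxidises the enol of the β-keto ester by one electron to the planar, electrophilic C4 radical, which adds to C5 of the E-C5=C10 alkene (ring A, 6-endo-trig); the tertiary C10 radical adds to C9 of the E-C8=C9 alkene (ring B, 6-endo-trig); Cu(OAc)2 oxidises the tertiary C8 radical through an alkylcopper species that loses a C17 hydrogen to give the exocyclic alkene, and aqueous acid then removes the dioxolane. The closest known reaction type is the oxidative free-radical polyene cyclisation of 2-alkyl-3-oxo esters with trivalent manganese and divalent copper acetates, including its 8-phenylmenthyl ester variant. C4 is set with the ester axial (β) and the methyl equatorial because the radical reacts through the rotamer in which the C3 carbonyl oxygen, not C2, eclipses the C4 methyl; C5 and C10 follow from the E-alkene in a chair–chair array (trans fusion), and C9 from the second E-alkene, which places the side chain equatorial (β). The absolute sense comes from the auxiliary, whose phenyl ring stacks over one face of the ester-conjugated radical so that C5 bonds to the open face. The step needs 6-endo over 5-exo closure twice, secured by the methyl groups on the inner alkene carbons C10 and C8, and exocyclic over endocyclic alkene formation, secured by the copper-mediated elimination. Because the C4 stereocentre of 9 is erased in the radical, both epimers of 9 converge on one product.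

Step 7
Reactants: 11 8-phenylmenthyl 3,13-dioxo-14,15-dinorlabd-8(17)-en-19-oate
Product: 12 15-ethyl 19-(8-phenylmenthyl) (13E)-3-oxolabda-8(17),13-diene-15,19-dioate
Conditions: (EtO)2P(O)CH2CO2Et, NaH, THF, 0 to 45 °C; minor Z isomer removed by chromatography
Reagents that add atoms: triethyl phosphonoacetate, CCOC(=O)CP(=O)(OCC)OCC
Why: Horner–Wadsworth–Emmons olefination attacks only the unhindered C13 methyl ketone (the C3 ketone is flanked by quaternary C4), and the E enoate is favoured under the equilibrating sodium conditions.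

Step 8
Reactants: 12 15-ethyl 19-(8-phenylmenthyl) (13E)-3-oxolabda-8(17),13-diene-15,19-dioate
Product: 13 15-ethyl 19-(8-phenylmenthyl) (13E)-3β-hydroxylabda-8(17),13-diene-15,19-dioate
Conditions: NaBH4, MeOH/THF, 0 °C to rt
Reagents that add atoms: none
Why: NaBH4 reduces only the ketone (enoate and hindered ester are inert), with hydride expected on the α face to give the equatorial 3β-alcohol, whose configuration is immaterial.

Step 9
Reactants: 13 15-ethyl 19-(8-phenylmenthyl) (13E)-3β-hydroxylabda-8(17),13-diene-15,19-dioate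
Product: 14 15-ethyl 19-(8-phenylmenthyl) (13E)-3β-(phenoxythiocarbonyloxy)labda-8(17),13-diene-15,19-dioate
Conditions: PhOC(S)Cl, pyridine, DMAP (cat.), CH2Cl2, rt
Reagents that add atoms: O-phenyl chlorothionoformate, S=C(Cl)Oc1ccccc1
Why: thioacylation under non-basic conditions gives the Barton–McCombie substrate and avoids retro-aldol opening of the β-hydroxy ester.

Step 10
Reactants: 14 15-ethyl 19-(8-phenylmenthyl) (13E)-3β-(phenoxythiocarbonyloxy)labda-8(17),13-diene-15,19-dioate
Product: 15 15-ethyl 19-(8-phenylmenthyl) (13E)-labda-8(17),13-diene-15,19-dioate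
Conditions: Bu3SnH, AIBN (cat.), toluene, 100 °C
Reagents that add atoms: none
Why: Barton–McCombie deoxygenation, in which the stannyl radical adds to C=S and the released secondary C3 radical is reduced by Bu3SnH faster than it can rearrange.

Step 11
Reactants: 15 15-ethyl 19-(8-phenylmenthyl) (13E)-labda-8(17),13-diene-15,19-dioate
Product: 16 15-ethyl 19-(8-phenylmenthyl) (13E)-8α,17-epoxylabd-13-ene-15,19-dioate
Conditions: mCPBA (1.1 equiv), NaHCO3, CH2Cl2, 0 °C
Reagents that add atoms: 3-chloroperbenzoic acid, O=C(OO)c1cccc(Cl)c1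
Why: Prilezhaev epoxidation takes the only electron-rich alkene (the enoate is deactivated) from the α face, the β face being shielded by the axial C20 methyl, which sets the C8–O bond α.

Step 12
Reactants: 16 15-ethyl 19-(8-phenylmenthyl) (13E)-8α,17-epoxylabd-13-ene-15,19-dioate
Product: 17 (13E)-labd-13-ene-8α,15,19-triol
Conditions: LiAlH4 (excess), THF, −20 °C to reflux; aqueous NaOH work-up; 1 recovered
Reagents that add atoms: none
Why: LiAlH4 opens the epoxide at the primary C17 (leaving the 8α tertiary alcohol and 8β methyl), reduces the enoate 1,2 to the allylic alcohol and the neopentyl ester to the C19 carbinol, releasing the auxiliary.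

Step 13
Reactants: 17 (13E)-labd-13-ene-8α,15,19-triol
Product: 18 (13E)-8α-hydroxylabd-13-ene-15,19-diyl diacetate
Conditions: Ac2O (3 equiv), pyridine, DMAP (cat.), CH2Cl2, 0 °C to rt
Reagents that add atoms: acetic anhydride, CC(=O)OC(C)=O
Why: both primary alcohols are acetylated while the hindered tertiary C8 alcohol does not react at room temperature.

Step 14
Reactants: 18 (13E)-8α-hydroxylabd-13-ene-15,19-diyl diacetate
Product: 19 (13E)-8α,15-dihydroxylabd-13-en-19-yl acetate
Conditions: immobilised Candida antarctica lipase B, pH 7 phosphate buffer/acetone, 30 °C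
Reagents that add atoms: none
Why: lipase-catalysed hydrolysis accepts the unhindered primary allylic C15 acetate and rejects the axial neopentyl C19 acetate, which is shielded by quaternary C4 and the syn-axial C20 methyl.

**Compound list**

1 | (−)-8-phenylmenthol, (1R,2S,5R)-5-methyl-2-(2-phenylpropan-2-yl)cyclohexan-1-ol | O[C@@H]1C[C@H](C)CC[C@H]1C(C)(C)c1ccccc1 | starting material
2 | ethyl 2-methyl-3-oxobutanoate | CCOC(=O)C(C)C(C)=O | starting material
3 | (1R,2S,5R)-8-phenylmenthyl 2-methyl-3-oxobutanoate (C2 epimers) | CC(=O)C(C)C(=O)O[C@@H]1C[C@H](C)CC[C@H]1C(C)(C)c1ccccc1 | intermediate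
4 | geranylacetone, (5E)-6,10-dimethylundeca-5,9-dien-2-one | CC(=O)CC/C=C(\C)CCC=C(C)C | starting material
5 | 2-[(3E)-4,8-dimethylnona-3,7-dien-1-yl]-2-methyl-1,3-dioxolane | CC1(CC/C=C(\C)CCC=C(C)C)OCCO1 | intermediate
6 | (2E,6E)-2,6-dimethyl-9-(2-methyl-1,3-dioxolan-2-yl)nona-2,6-dien-1-ol | CC1(CC/C=C(\C)CC/C=C(\C)CO)OCCO1 | intermediate
7 | 2-[(3E,7E)-9-bromo-4,8-dimethylnona-3,7-dien-1-yl]-2-methyl-1,3-dioxolane | CC1(CC/C=C(\C)CC/C=C(\C)CBr)OCCO1 | intermediate
8 | sodium lithium dianion of 3 | [Na+].[Li+].C=C([O-])C(C)=C([O-])O[C@@H]1C[C@H](C)CC[C@H]1C(C)(C)c1ccccc1 | intermediate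
9 | (1R,2S,5R)-8-phenylmenthyl (6E,10E)-14,14-(ethylenedioxy)-2,6,10-trimethyl-3-oxopentadeca-6,10-dienoate (C2 epimers) | CC1(CC/C=C(\C)CC/C=C(\C)CCC(=O)C(C)C(=O)O[C@@H]2C[C@H](C)CC[C@H]2C(C)(C)c2ccccc2)OCCO1 | intermediate
10 | 8-phenylmenthyl 13,13-(ethylenedioxy)-3-oxo-14,15-dinorlabd-8(17)-en-19-oate | O=C(O[C@@H]3C[C@H](C)CC[C@H]3C(C)(C)c3ccccc3)[C@@]1(C)C(=O)CC[C@]2(C)[C@@H](CCC3(C)OCCO3)C(=C)CC[C@@H]12 | intermediate
11 | 8-phenylmenthyl 3,13-dioxo-14,15-dinorlabd-8(17)-en-19-oate | O=C(O[C@@H]3C[C@H](C)CC[C@H]3C(C)(C)c3ccccc3)[C@@]1(C)C(=O)CC[C@]2(C)[C@@H](CCC(C)=O)C(=C)CC[C@@H]12 | intermediate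
12 | 15-ethyl 19-(8-phenylmenthyl) (13E)-3-oxolabda-8(17),13-diene-15,19-dioate | O=C(O[C@@H]3C[C@H](C)CC[C@H]3C(C)(C)c3ccccc3)[C@@]1(C)C(=O)CC[C@]2(C)[C@@H](CC/C(C)=C/C(=O)OCC)C(=C)CC[C@@H]12 | intermediate
13 | 15-ethyl 19-(8-phenylmenthyl) (13E)-3β-hydroxylabda-8(17),13-diene-15,19-dioate | O=C(O[C@@H]3C[C@H](C)CC[C@H]3C(C)(C)c3ccccc3)[C@@]1(C)[C@@H](O)CC[C@]2(C)[C@@H](CC/C(C)=C/C(=O)OCC)C(=C)CC[C@@H]12 | intermediate
14 | 15-ethyl 19-(8-phenylmenthyl) (13E)-3β-(phenoxythiocarbonyloxy)labda-8(17),13-diene-15,19-dioate | O=C(O[C@@H]3C[C@H](C)CC[C@H]3C(C)(C)c3ccccc3)[C@@]1(C)[C@@H](OC(=S)Oc3ccccc3)CC[C@]2(C)[C@@H](CC/C(C)=C/C(=O)OCC)C(=C)CC[C@@H]12 | intermediate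
15 | 15-ethyl 19-(8-phenylmenthyl) (13E)-labda-8(17),13-diene-15,19-dioate | O=C(O[C@@H]3C[C@H](C)CC[C@H]3C(C)(C)c3ccccc3)[C@@]1(C)CCC[C@]2(C)[C@@H](CC/C(C)=C/C(=O)OCC)C(=C)CC[C@@H]12 | intermediate
16 | 15-ethyl 19-(8-phenylmenthyl) (13E)-8α,17-epoxylabd-13-ene-15,19-dioate | O=C(O[C@@H]3C[C@H](C)CC[C@H]3C(C)(C)c3ccccc3)[C@@]1(C)CCC[C@]2(C)[C@@H](CC/C(C)=C/C(=O)OCC)[C@]3(OC3)CC[C@@H]12 | intermediate
17 | (13E)-labd-13-ene-8α,15,19-triol | OC[C@@]1(C)CCC[C@]2(C)[C@@H](CC/C(C)=C/CO)[C@](C)(O)CC[C@@H]12 | intermediate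
18 | (13E)-8α-hydroxylabd-13-ene-15,19-diyl diacetate | CC(=O)OC[C@@]1(C)CCC[C@]2(C)[C@@H](CC/C(C)=C/COC(C)=O)[C@](C)(O)CC[C@@H]12 | intermediate
19 | (13E)-8α,15-dihydroxylabd-13-en-19-yl acetate | CC(=O)OC[C@@]1(C)CCC[C@]2(C)[C@@H](CC/C(C)=C/CO)[C@](C)(O)CC[C@@H]12 | target

**Step count and risks**

Total step count: 14. Longest linear sequence: 13 steps (4 to 19, steps 2 to 14).

Steps most likely to fail:

1. Step 6. The risk is poor discrimination between the two faces of the C4 radical by the auxiliary, together with loss of material to premature oxidation. The fallback replaces auxiliary control by resolution and sets out from 2 and 7. The sodium lithium dianion of 2 F1 (NaH, then n-BuLi, THF, 0 °C) is alkylated with 7 to ethyl (6E,10E)-14,14-(ethylenedioxy)-2,6,10-trimethyl-3-oxopentadeca-6,10-dienoate F2. Mn(OAc)3·2H2O and Cu(OAc)2·H2O in AcOH give the racemic ketal bicycle F3, hydrolysed in the same flask to racemic ethyl 3,13-dioxo-14,15-dinorlabd-8(17)-en-19-oate F4. F4 is resolved by preparative chromatography on a chiral stationary phase. The enantiomer with the configuration of 11 is taken through the operations of steps 7 to 11: diethyl (13E)-3-oxolabda-8(17),13-diene-15,19-dioate F5, its 3β-alcohol F6, the phenyl thionocarbonate F7, diethyl (13E)-labda-8(17),13-diene-15,19-dioate F8 and its 8α,17-epoxide F9. LiAlH4 reduction of F9 returns to the route at 17.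

2. Step 11. The risk is insufficient facial selectivity in oxygen transfer to the exocyclic alkene, which would erode the C8 configuration.

3. Step 14. The risk is incomplete discrimination between the two primary acetates, leading to over-hydrolysis or stalled conversion. The fallback uses protecting-group differentiation and sets out from 17. TBSCl (1.05 equiv) and imidazole in CH2Cl2 at −20 °C silylate only the unhindered allylic C15 hydroxyl to give (13E)-15-(tert-butyldimethylsilyloxy)labd-13-ene-8α,19-diol F10. Ac2O, pyridine and DMAP give its 19-acetate F11. HF·pyridine in THF removes the silyl ether and returns to the route at 19.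

**Further compounds**

F1 | step 6 | sodium lithium dianion of 2 | [Na+].[Li+].C=C([O-])C(C)=C([O-])OCC
F2 | step 6 | ethyl (6E,10E)-14,14-(ethylenedioxy)-2,6,10-trimethyl-3-oxopentadeca-6,10-dienoate | CC1(CC/C=C(\C)CC/C=C(\C)CCC(=O)C(C)C(=O)OCC)OCCO1
F3 | step 6 | ethyl 13,13-(ethylenedioxy)-3-oxo-14,15-dinorlabd-8(17)-en-19-oate (racemate, enantiomer kept is shown) | CCOC(=O)[C@@]1(C)C(=O)CC[C@]2(C)[C@@H](CCC3(C)OCCO3)C(=C)CC[C@@H]12
F4 | step 6 | ethyl 3,13-dioxo-14,15-dinorlabd-8(17)-en-19-oate (racemate then resolved, enantiomer kept is shown) | CCOC(=O)[C@@]1(C)C(=O)CC[C@]2(C)[C@@H](CCC(C)=O)C(=C)CC[C@@H]12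
F5 | step 6 | diethyl (13E)-3-oxolabda-8(17),13-diene-15,19-dioate | CCOC(=O)[C@@]1(C)C(=O)CC[C@]2(C)[C@@H](CC/C(C)=C/C(=O)OCC)C(=C)CC[C@@H]12
F6 | step 6 | diethyl (13E)-3β-hydroxylabda-8(17),13-diene-15,19-dioate | CCOC(=O)[C@@]1(C)[C@@H](O)CC[C@]2(C)[C@@H](CC/C(C)=C/C(=O)OCC)C(=C)CC[C@@H]12
F7 | step 6 | diethyl (13E)-3β-(phenoxythiocarbonyloxy)labda-8(17),13-diene-15,19-dioate | CCOC(=O)[C@@]1(C)[C@@H](OC(=S)Oc3ccccc3)CC[C@]2(C)[C@@H](CC/C(C)=C/C(=O)OCC)C(=C)CC[C@@H]12
F8 | step 6 | diethyl (13E)-labda-8(17),13-diene-15,19-dioate | CCOC(=O)[C@@]1(C)CCC[C@]2(C)[C@@H](CC/C(C)=C/C(=O)OCC)C(=C)CC[C@@H]12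
F9 | step 6 | diethyl (13E)-8α,17-epoxylabd-13-ene-15,19-dioate | CCOC(=O)[C@@]1(C)CCC[C@]2(C)[C@@H](CC/C(C)=C/C(=O)OCC)[C@]3(OC3)CC[C@@H]12
F10 | step 14 | (13E)-15-(tert-butyldimethylsilyloxy)labd-13-ene-8α,19-diol | OC[C@@]1(C)CCC[C@]2(C)[C@@H](CC/C(C)=C/CO[Si](C)(C)C(C)(C)C)[C@](C)(O)CC[C@@H]12
F11 | step 14 | (13E)-15-(tert-butyldimethylsilyloxy)-8α-hydroxylabd-13-en-19-yl acetate | CC(=O)OC[C@@]1(C)CCC[C@]2(C)[C@@H](CC/C(C)=C/CO[Si](C)(C)C(C)(C)C)[C@](C)(O)CC[C@@H]12
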